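## Retrosynthetic overview

1. Target acid ⇒ Mitsunobu C–O disconnection into umbelliferone and a homoallylic primary alcohol; the acid is carried as a silyl-protected primary alcohol and oxidised last.
2. Homoallylic alcohol ⇒ [2,3]-Wittig–Still shift of the stannylmethyl ether of a 3β-allylic alcohol (sets C-1 and moves the alkene to C-2/C-3).
3. Allylic alcohol ⇒ transposed enone ⇒ vinylogous ester ⇒ epoxy ketone (Stork–Danheiser 1,3-carbonyl transposition, then Luche reduction).
4. Epoxy ketone ⇒ key intermolecular Michael addition of the C-6 enolate of 6-methylcarvone epoxide to tert-butyl acrylate (quaternary carbon, chain anti to isopropenyl).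
5. 6-Methylcarvone epoxide ⇒ (S)-carvone. No carbocycle is built: the cyclohexene comes from carvone and the coumarin from umbelliferone; the only ring formed is a temporary oxirane (step 2), opened again in step 4.

Convention: ring carbons keep the carvone locants throughout (C-1 = original carbonyl carbon, C-2 = methyl-bearing carbon, C-5 = isopropenyl-bearing carbon, C-6 = carbon that becomes quaternary). β = the face of the isopropenyl group, α = the opposite face.

## Route

Step 1
Reactants: 1 (S)-(+)-carvone
Product: 3 trans-6-methylcarvone, via lithium dienolate 2 (not isolated)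
Conditions: LiN(i-Pr)2 (1.05 equiv), THF, −78 °C; MeI, −78 → 0 °C
Reagents that add atoms: iodomethane, CI
Why: Kinetic α′-deprotonation gives the cross-conjugated lithium dienolate, whose C-alkylation (enolate alkylation) installs the C-6 methyl; its configuration (trans major) is irrelevant because C-6 is re-enolised in step 3.

Step 2
Reactants: 3 trans-6-methylcarvone
Product: 4 6-methylcarvone 2α,3α-epoxide
Conditions: 35% aq. H2O2, NaOH (0.3 equiv), MeOH, 0 °C
Reagents that add atoms: hydrogen peroxide, OO
Why: Weitz–Scheffer nucleophilic epoxidation touches only the electron-poor enone alkene, hydroperoxide adding to C-3 anti to the isopropenyl group (α-oxirane); the oxirane removes the enone acceptor and leaves C-6 as the only enolisable carbon.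

Step 3
Reactants: 4 6-methylcarvone 2α,3α-epoxide; 5 tert-butyl acrylate
Product: 7 epoxy keto ester with quaternary C-6, via potassium enolate 6 (not isolated)
Conditions: KOt-Bu (0.2 equiv), t-BuOH/THF (1:1), 0 °C → rt, slow addition of 5 (1.3 equiv)
Reagents that add atoms: none
Why: Base-catalysed intermolecular Michael addition in which the only possible enolate (C-2 has no hydrogen) adds to the acrylate from the α face, anti to the adjacent pseudoaxial isopropenyl group, fixing C-6 with methyl β and the propanoate chain α; with no enone present the adduct ester enolate can only be protonated by t-BuOH.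

Step 4
Reactants: 7 epoxy keto ester
Product: 8 β-hydroxy ketone
Conditions: SmI2 (2.5 equiv), THF/MeOH, −78 °C
Reagents that add atoms: none
Why: Single-electron reduction of the α,β-epoxy ketone (ketyl formation, cleavage of the C-2–O bond, protonation of the samarium enolate) gives the β-hydroxy ketone without touching the ester or the isopropenyl group; the C-2 and C-3 configurations are erased in steps 5 and 6.

Step 5
Reactants: 8 β-hydroxy ketone
Product: 9 2-methyl-1,3-diketone
Conditions: Dess–Martin periodinane, CH2Cl2, 0 °C → rt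
Reagents that add atoms: none
Why: Dess–Martin oxidation of the secondary alcohol gives the 1,3-diketone under near-neutral conditions that avoid retro-aldol cleavage.

Step 6
Reactants: 9 2-methyl-1,3-diketone
Product: 10 3-methoxy enone
Conditions: HC(OMe)3, MeOH, TsOH·H2O (5 mol %), rt
Reagents that add atoms: trimethyl orthoformate, COC(OC)OC; methanol, CO
Why: Acid-catalysed enol etherification (vinylogous ester formation) occurs at the unhindered C-3 carbonyl and keeps the C-1 carbonyl next to the quaternary C-6 as the ketone, as is usual for 4,4-disubstituted cyclohexane-1,3-diones.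

Step 7
Reactants: 10 3-methoxy enone
Product: 12 transposed hydroxy enone, via enol ether carbinol 11 (not isolated)
Conditions: LiAlH4, Et2O, 0 °C → rt; then 1 M HCl, THF, 0 °C, 15 min
Reagents that add atoms: none
Why: Stork–Danheiser transposition, in which hydride adds 1,2 to the C-1 carbonyl (and reduces the tert-butyl ester to the primary alcohol) and brief acid hydrolysis of the β-methoxy allylic alcohol with loss of water gives the C-3 enone with the alkene at C-1/C-2.

Step 8
Reactants: 12 transposed hydroxy enone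
Product: 13 3β-allylic alcohol diol
Conditions: NaBH4, CeCl3·7H2O, MeOH, −78 → −20 °C
Reagents that add atoms: none
Why: Luche 1,2-reduction in which hydride attacks the C-3 carbonyl from the α face, anti to the isopropenyl group (the carvone to cis-carveol selectivity), giving the 3β alcohol cis to isopropenyl.

Step 9
Reactants: 13 3β-allylic alcohol diol
Product: 14 primary silyl ether
Conditions: TBSCl (1.05 equiv), imidazole, CH2Cl2, −20 → 0 °C
Reagents that add atoms: tert-butyldimethylsilyl chloride, CC(C)(C)[Si](C)(C)Cl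
Why: Silylation discriminates the unhindered primary hydroxyl from the secondary allylic one and masks the future acid terminus for the organolithium step.

Step 10
Reactants: 14 primary silyl ether
Product: 16 3β-stannylmethyl ether, via potassium alkoxide 15 (not isolated)
Conditions: KH, THF, 0 °C; Bu3SnCH2I, 0 °C → rt
Reagents that add atoms: tributyl(iodomethyl)stannane, CCCC[Sn](CCCC)(CCCC)CI
Why: Williamson etherification of the potassium alkoxide with the iodomethylstannane gives the Still stannylmethyl ether with retention at C-3.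

Step 11
Reactants: 16 3β-stannylmethyl ether
Product: 18 homoallylic alcohol, via lithiomethyl ether 17 (not isolated)
Conditions: n-BuLi (1.3 equiv), THF, −78 → −30 °C; then H2O
Reagents that add atoms: none
Why: Tin–lithium exchange triggers the [2,3]-Wittig–Still rearrangement, a suprafacial shift that delivers CH2O to C-1 on the β face from which the C-3–O bond departs, so C-1 is set with CH2OH cis to the C-6 methyl and the isopropenyl group while the alkene moves to C-2/C-3.

Step 12
Reactants: 18 homoallylic alcohol; 19 umbelliferone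
Product: 20 umbelliferyl ether silyl ether
Conditions: PPh3, DIAD, THF, 0 °C → rt (45 °C if slow)
Reagents that add atoms: none
Why: Mitsunobu etherification in which the acidic phenol (pKa about 7.8) displaces the activated primary oxyphosphonium; no stereocentre is involved and the lactone and silyl ether are inert.

Step 13
Reactants: 20 umbelliferyl ether silyl ether
Product: 21 primary alcohol
Conditions: HF·pyridine, pyridine/THF, 0 °C → rt
Reagents that add atoms: none
Why: Buffered HF cleaves the primary silyl ether (desilylation driven by Si–F bond formation) without affecting the coumarin, the aryl ether or the acid-sensitive 1,1-disubstituted alkene.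

Step 14
Reactants: 21 primary alcohol
Product: 22 aldehyde
Conditions: Dess–Martin periodinane, CH2Cl2, 0 °C → rt
Reagents that add atoms: none
Why: Dess–Martin oxidation stops cleanly at the aldehyde and leaves both alkenes and the coumarin untouched.

Step 15
Reactants: 22 aldehyde
Product: 23 CNP0103683.1
Conditions: NaClO2, NaH2PO4, 2-methyl-2-butene, t-BuOH/H2O, 0 °C → rt
Reagents that add atoms: sodium chlorite, [Na+].[O-]Cl=O
Why: Pinnick oxidation converts the aldehyde to the acid under buffered conditions, 2-methyl-2-butene scavenging HOCl so that the alkenes and the electron-rich aryl ether are not chlorinated.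

## Compound list

1 | (S)-(+)-carvone, (5S)-2-methyl-5-(prop-1-en-2-yl)cyclohex-2-en-1-one | C=C(C)[C@H]1CC=C(C)C(=O)C1 | starting material
2 | lithium cross-conjugated dienolate of 1 (O–C-1=C-6, C-2=C-3) | C=C(C)[C@H]1CC=C(C)C(O[Li])=C1 | intermediate
3 | trans-6-methylcarvone, (5S,6R)-2,6-dimethyl-5-(prop-1-en-2-yl)cyclohex-2-en-1-one (minor 6S epimer carried along) | C=C(C)[C@H]1CC=C(C)C(=O)[C@@H]1C | intermediate
4 | 2α,3α-epoxy-2,6-dimethyl-5β-(prop-1-en-2-yl)cyclohexan-1-one (oxirane trans to isopropenyl; C-6 epimers, 6α-methyl drawn) | C=C(C)[C@H]1C[C@@H]2O[C@]2(C)C(=O)[C@@H]1C | intermediate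
5 | tert-butyl acrylate | C=CC(=O)OC(C)(C)C | starting material
6 | potassium C-1/C-6 enolate of 4 | C=C(C)[C@H]1C[C@@H]2O[C@]2(C)C(O[K])=C1C | intermediate
7 | tert-butyl 3-[2α,3α-epoxy-2,6β-dimethyl-1-oxo-5β-(prop-1-en-2-yl)cyclohexan-6α-yl]propanoate | C=C(C)[C@H]1C[C@@H]2O[C@]2(C)C(=O)[C@]1(C)CCC(=O)OC(C)(C)C | intermediate
8 | tert-butyl 3-[3α-hydroxy-2,6β-dimethyl-1-oxo-5β-(prop-1-en-2-yl)cyclohexan-6α-yl]propanoate (C-2 epimers) | C=C(C)[C@H]1C[C@H](O)C(C)C(=O)[C@]1(C)CCC(=O)OC(C)(C)C | intermediate
9 | tert-butyl 3-[2,6β-dimethyl-1,3-dioxo-5β-(prop-1-en-2-yl)cyclohexan-6α-yl]propanoate (keto/enol mixture) | C=C(C)[C@H]1CC(=O)C(C)C(=O)[C@]1(C)CCC(=O)OC(C)(C)C | intermediate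
10 | tert-butyl 3-[3-methoxy-2,6β-dimethyl-1-oxo-5β-(prop-1-en-2-yl)cyclohex-2-en-6α-yl]propanoate | C=C(C)[C@H]1CC(OC)=C(C)C(=O)[C@]1(C)CCC(=O)OC(C)(C)C | intermediate
11 | 3-[1-hydroxy-3-methoxy-2,6β-dimethyl-5β-(prop-1-en-2-yl)cyclohex-2-en-6α-yl]propan-1-ol (C-1 epimers; present as aluminium alkoxide until the acid quench) | C=C(C)[C@H]1CC(OC)=C(C)C(O)[C@]1(C)CCCO | intermediate
12 | 3-[2,6β-dimethyl-3-oxo-5β-(prop-1-en-2-yl)cyclohex-1-en-6α-yl]propan-1-ol | C=C(C)[C@H]1CC(=O)C(C)=C[C@]1(C)CCCO | intermediate
13 | 3-[3β-hydroxy-2,6β-dimethyl-5β-(prop-1-en-2-yl)cyclohex-1-en-6α-yl]propan-1-ol (3-OH cis to isopropenyl) | C=C(C)[C@H]1C[C@@H](O)C(C)=C[C@]1(C)CCCO | intermediate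
14 | primary tert-butyldimethylsilyl ether of 13 | C=C(C)[C@H]1C[C@@H](O)C(C)=C[C@]1(C)CCCO[Si](C)(C)C(C)(C)C | intermediate
15 | potassium 3β-alkoxide of 14 | C=C(C)[C@H]1C[C@@H](O[K])C(C)=C[C@]1(C)CCCO[Si](C)(C)C(C)(C)C | intermediate
16 | 3β-[(tributylstannyl)methoxy] ether of 14 | C=C(C)[C@H]1C[C@@H](OC[Sn](CCCC)(CCCC)CCCC)C(C)=C[C@]1(C)CCCO[Si](C)(C)C(C)(C)C | intermediate
17 | 3β-(lithiomethoxy) ether derived from 16 | C=C(C)[C@H]1C[C@@H](OC[Li])C(C)=C[C@]1(C)CCCO[Si](C)(C)C(C)(C)C | intermediate
18 | [6α-(3-{[tert-butyl(dimethyl)silyl]oxy}propyl)-2,6β-dimethyl-5β-(prop-1-en-2-yl)cyclohex-2-en-1β-yl]methanol (1-H α) | C=C(C)[C@H]1CC=C(C)[C@@H](CO)[C@]1(C)CCCO[Si](C)(C)C(C)(C)C | intermediate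
19 | umbelliferone (7-hydroxy-2H-chromen-2-one) | O=c1ccc2ccc(O)cc2o1 | starting material
20 | 7-{[6α-(3-{[tert-butyl(dimethyl)silyl]oxy}propyl)-2,6β-dimethyl-5β-(prop-1-en-2-yl)cyclohex-2-en-1β-yl]methoxy}-2H-chromen-2-one | C=C(C)[C@H]1CC=C(C)[C@@H](COc2ccc3ccc(=O)oc3c2)[C@]1(C)CCCO[Si](C)(C)C(C)(C)C | intermediate
21 | 7-{[6α-(3-hydroxypropyl)-2,6β-dimethyl-5β-(prop-1-en-2-yl)cyclohex-2-en-1β-yl]methoxy}-2H-chromen-2-one | C=C(C)[C@H]1CC=C(C)[C@@H](COc2ccc3ccc(=O)oc3c2)[C@]1(C)CCCO | intermediate
22 | 3-[2,6β-dimethyl-1β-{[(2-oxo-2H-chromen-7-yl)oxy]methyl}-5β-(prop-1-en-2-yl)cyclohex-2-en-6α-yl]propanal | C=C(C)[C@H]1CC=C(C)[C@@H](COc2ccc3ccc(=O)oc3c2)[C@]1(C)CCC=O | intermediate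
23 | CNP0103683.1, 3-[(1R,2R,6R)-1,3-dimethyl-2-{[(2-oxo-2H-chromen-7-yl)oxy]methyl}-6-(prop-1-en-2-yl)cyclohex-3-en-1-yl]propanoic acid | C=C(C)[C@H]1CC=C(C)[C@@H](COc2ccc3ccc(=O)oc3c2)[C@]1(C)CCC(=O)O | target

## Step count and risks

Total step count: 15. Longest linear sequence: 15 steps (1 → 23); tert-butyl acrylate 5 and umbelliferone 19 are bought.

Steps most likely to fail:

Step 3 (Michael addition). The hindered, tetrasubstituted enolate may add sluggishly, the epoxy ketone may not tolerate alkoxide, or the face selectivity may be eroded by the α-oxirane. Fallback, setting out from 4 and coming back at 7: the quaternary carbon is made by enolate alkylation instead. LiN(i-Pr)2 (THF, −78 °C) then allyl bromide gives 6α-allyl-2α,3α-epoxy-2,6β-dimethyl-5β-(prop-1-en-2-yl)cyclohexan-1-one F1, the electrophile again entering anti to isopropenyl. Chemoselective hydroboration of the monosubstituted alkene with disiamylborane, (Me2CHCHMe)2BH, and NaBO3·4H2O work-up gives the 3-hydroxypropyl epoxy ketone F2; the isopropenyl group and the doubly flanked ketone react far more slowly. Oxidation with 2,2,6,6-tetramethylpiperidin-1-oxyl and PhI(OAc)2 in MeCN/H2O gives the epoxy keto propanoic acid F3. Boc2O, 4-(dimethylamino)pyridine and t-BuOH then return the tert-butyl ester 7.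

Step 6 (regioselective enol ether). If O-methylation also occurs at the C-1 oxygen, that isomer leads back to the untransposed enone after step 7; the isopropenyl group also sees acid here. Fallback, setting out from 7 and coming back at 13: the transposition is done without a diketone by a Wharton rearrangement. N2H4·H2O with AcOH (MeOH, 0 °C → rt) converts 7 into the transposed 3α-allylic alcohol ester F4. Dess–Martin oxidation gives the transposed enone ester F5. Luche reduction (NaBH4, CeCl3·7H2O, MeOH, −78 °C) gives the 3β-allylic alcohol ester F6. LiAlH4 (THF, 0 °C) reduces the tert-butyl ester and returns diol 13. This is held in reserve because hydrazone formation at a ketone flanked by two fully substituted carbons may be slow.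

Step 11 ([2,3]-Wittig–Still). The shift needs the C-3–O bond pseudoaxial, which puts the isopropenyl group axial, so a [1,2]-shift or simple protonation to the methyl ether may compete. Fallback, setting out from 14 and coming back at 18: the carbon is delivered by a thermal, neutral [2,3] shift at the amide oxidation level (Büchi rearrangement). Heating 14 with N,N-dimethylformamide dimethyl acetal (xylene, 140 °C) gives the β,γ-unsaturated 1β-(N,N-dimethylcarboxamide) F7 through the alkoxy(amino)carbene, with the same suprafacial transfer from the 3β oxygen. LiNH2BH3 (THF, 0 °C → rt) reduces the tertiary amide to the primary alcohol 18.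

Further compounds
F1 | step 3 | 6α-allyl-2α,3α-epoxy-2,6β-dimethyl-5β-(prop-1-en-2-yl)cyclohexan-1-one | C=C(C)[C@H]1C[C@@H]2O[C@]2(C)C(=O)[C@]1(C)CC=C
F2 | step 3 | 2α,3α-epoxy-6α-(3-hydroxypropyl)-2,6β-dimethyl-5β-(prop-1-en-2-yl)cyclohexan-1-one | C=C(C)[C@H]1C[C@@H]2O[C@]2(C)C(=O)[C@]1(C)CCCO
F3 | step 3 | 3-[2α,3α-epoxy-2,6β-dimethyl-1-oxo-5β-(prop-1-en-2-yl)cyclohexan-6α-yl]propanoic acid | C=C(C)[C@H]1C[C@@H]2O[C@]2(C)C(=O)[C@]1(C)CCC(=O)O
F4 | step 6 | tert-butyl 3-[3α-hydroxy-2,6β-dimethyl-5β-(prop-1-en-2-yl)cyclohex-1-en-6α-yl]propanoate | C=C(C)[C@H]1C[C@H](O)C(C)=C[C@]1(C)CCC(=O)OC(C)(C)C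
F5 | step 6 | tert-butyl 3-[2,6β-dimethyl-3-oxo-5β-(prop-1-en-2-yl)cyclohex-1-en-6α-yl]propanoate | C=C(C)[C@H]1CC(=O)C(C)=C[C@]1(C)CCC(=O)OC(C)(C)C
F6 | step 6 | tert-butyl 3-[3β-hydroxy-2,6β-dimethyl-5β-(prop-1-en-2-yl)cyclohex-1-en-6α-yl]propanoate | C=C(C)[C@H]1C[C@@H](O)C(C)=C[C@]1(C)CCC(=O)OC(C)(C)C
F7 | step 11 | 6α-(3-{[tert-butyl(dimethyl)silyl]oxy}propyl)-N,N,2,6β-tetramethyl-5β-(prop-1-en-2-yl)cyclohex-2-ene-1β-carboxamide | C=C(C)[C@H]1CC=C(C)[C@@H](C(=O)N(C)C)[C@]1(C)CCCO[Si](C)(C)C(C)(C)C
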